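Target read 46.0% in the north-west run and 45.0% in the north-east run at 8.00 min. You wanted a quick number for a charge of 0.019 M.

| flask | starting material | remark | time |
|---|---|---|---|
| north-west | 0.0095 M | run made earlier |  |
| north-east | 0.014 M | run made earlier |  |
| flask | 0.019 M |  | 8.0 min |

| run | time / min | intermediate A / % | starting material / % | target / % | intermediate B / % | intermediate C / % |
|---|---|---|---|---|---|---|
| north-west | 1.50 | 8.2 | 11.2 | 3.3 | 69.3 | 7.5 |
| north-west | 3.00 | 3.3 | 1.8 | 12.5 | 62.4 | 19.2 |
| north-west | 5.00 | 2.8 | 3.2 | 28.1 | 45.9 | 21.0 |
| north-west | 6.00 | 0.3 | 0.6 | 33.6 | 38.9 | 22.5 |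
| north-west | 8.00 | 1.9 | 0.7 | 46.0 | 25.9 | 25.5 |
| north-east | 0.667 | 21.7 | 27.2 | 1.3 | 46.6 | 3.0 |
| north-east | 1.33 | 10.6 | 11.2 | 4.4 | 68.2 | 6.9 |
| north-east | 2.50 | 5.1 | 4.3 | 9.6 | 65.7 | 16.3 |
| north-east | 4.00 | 0.9 | 1.4 | 21.2 | 53.1 | 20.7 |
| north-east | 8.00 | 2.6 | 1.8 | 45.0 | 28.0 | 23.9 |

(each reading ± 1 percentage point)

- the numbers in the tables scatter by 1 percentage point (one standard deviation)
- a reading or a percentage of target counts all its forms, free or not
- a reading or a percentage of starting material is of its free form alone

1. where most of what was charged as starting material, at 8.0 min is found (intermediate A / target / intermediate C / starting material / intermediate B)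
2. the largest share itself, whichever of these holds it, in percent of the starting material charged

I wrote the mass balance of the starting material. I took target as what was charged, less what the readings put in intermediate B, intermediate C, intermediate A and free starting material. Intermediate B was still falling late in both runs, so it carried the reckoning. I treated its late fall as first order, a loss that has no charge in it when told in percent. The north-west run gave 0.176 min⁻¹ and the north-east run gave 0.155 min⁻¹, and I took the mean, 0.165 min⁻¹. That mean is my loss constant of intermediate B: the fall of the logarithm of its percentage per minute, late in a run.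

From the north-east reading of 53.1% at 4.00 min, this constant gave my estimate for the new flask: intermediate B at 27.4% at 8.0 min. The means of the last readings of both runs gave intermediate C 24.7%, and intermediate A with free starting material 3.50% together. The balance left target in the new flask at 44.4%, ahead of intermediate B and intermediate C.

Your forecast said target at 45%, against my 44.4%: “The whole percentage-versus-time profile nearly overlays”.

The flask gave target at 44.8%, with intermediate B at 27.8% and intermediate C at 24.1%.

    starting material ⇌ intermediate A (K = 1.50, k = 0.0500 s⁻¹)
    starting material → decomposition product (k = 3.20 × 10⁻⁵ s⁻¹)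
    intermediate A ⇌ intermediate B (K = 20.0, k = 0.0550 s⁻¹)
    intermediate B → intermediate C (k = 0.00300 s⁻¹)
    starting material + target ⇌ idle adduct, settled at all times (K = 61.0 M⁻¹)
    intermediate C ⇌ target (K = 2.70, k = 0.00980 s⁻¹)

The neighbouring flask was this one read at 5.0 min. I ran the loss constant backward from the flask's intermediate B at 8.0 min and got 45.6%. The balance, with intermediate C at 21.9%, intermediate A at 2.49% and free starting material at 1.8%, left target 28.2%. That flask held most in intermediate B, at 45.6%, with target at 27.7%.

The earlier runs and the new flask come from a simulation with constants of no real substance; noise was put on by code.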